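The 7-oxabicyclo[2.2.1]heptane core (bridge O7; C1 quaternary, methyl; C2; C3 quaternary; C4–H; C5 and C6 methylenes) is cut at C1–C6 and C1–O7. The oxolane ring O7–C1–C6–C5–C4 is grown from an oxetane O7–C4–C5–C6: a copper carbenoid at C1, made possible by a temporary ketone at C2 beside the ether carbon C1, is captured by the oxetane oxygen, and the oxonium ylide shifts C6 from O7 to C1. One operation forms both bonds, the quaternary bridgehead and the bicycle. The precursor is an acyclic α-diazo ketone whose quaternary C3, set together with C4 by geranylboration, carries the oxetane; the side chains are finished afterwards.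

Key step: step 9

Remark: (S)-TRIP is taken to deliver the allyl group to the Si face of aldehyde 3, by analogy with the Re-face preference known for (R)-TRIP in aldehyde allylborations; if the sense is opposite, the enantiomeric catalyst is used.

Step 1
Reactants: 1 geranyl acetate, (2E)-3,7-dimethylocta-2,6-dien-1-yl acetate
Product: 2 2-[(2E)-3,7-dimethylocta-2,6-dien-1-yl]-4,4,5,5-tetramethyl-1,3,2-dioxaborolane (geranyl-Bpin)
Conditions: B2pin2, Pd(dba)2 (3 mol %), DMSO, 50 °C
Reagents that add atoms: bis(pinacolato)diboron, CC1(C)OB(OC1(C)C)B1OC(C)(C)C(C)(C)O1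
Why: Miyaura-type allylic borylation: zerovalent palladium ionises the allylic acetate to a π-allyl complex that is borylated at the unsubstituted terminus, which should give the linear boronate with the (E)-geometry kept.

Step 2
Reactants: 2 geranyl-Bpin, 3 3-[(tert-butyldimethylsilyl)oxy]propanal
Product: 5 (3R,4S)-1-[(tert-butyldimethylsilyl)oxy]-4-ethenyl-4,8-dimethylnon-7-en-3-ol, via homoallyl pinacol borate 4 (not isolated)
Conditions: (S)-TRIP (5 mol %), 4 Å molecular sieves, toluene, −30 to 0 °C; aq NaHCO3 work-up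
Reagents that add atoms: none
Why: Chiral-phosphoric-acid-catalysed allylboration through a closed chair transition state with the aldehyde chain equatorial: the (E)-geometry of 2 places the 4-methylpent-3-enyl group anti and the methyl group syn to the new hydroxyl, so the quaternary carbon (future C3) and the carbinol (future C4) are set in one bond formation, and (S)-TRIP is chosen to direct the allyl group to the Si face of the aldehyde.

Step 3
Reactants: 5 (3R,4S)-1-[(tert-butyldimethylsilyl)oxy]-4-ethenyl-4,8-dimethylnon-7-en-3-ol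
Product: 6 (3R,4S)-4-ethenyl-4,8-dimethylnon-7-ene-1,3-diol
Conditions: camphorsulfonic acid (10 mol %), MeOH, 0 °C
Reagents that add atoms: none
Why: Acid-catalysed methanolysis cleaves the primary silyl ether and leaves the alkenes and both stereocentres untouched.

Step 4
Reactants: 6 (3R,4S)-4-ethenyl-4,8-dimethylnon-7-ene-1,3-diol
Product: 8 (2R)-2-[(3S)-3,7-dimethylocta-1,6-dien-3-yl]oxetane, via primary monotosylate 7 (not isolated)
Conditions: KOt-Bu (1.05 equiv), THF, 0 °C; TsCl (1.0 equiv); then KOt-Bu (1.2 equiv), 0 °C to rt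
Reagents that add atoms: none
Why: One-pot Williamson oxetane synthesis: the primary alkoxide is sulfonylated selectively and the hindered secondary alkoxide then closes the four-membered ring by 4-exo-tet displacement, so the C–O stereocentre is retained.

Step 5
Reactants: 8 (2R)-2-[(3S)-3,7-dimethylocta-1,6-dien-3-yl]oxetane
Product: 9 (3R)-3,7-dimethyl-3-[(2R)-oxetan-2-yl]oct-6-en-2-one
Conditions: Pd(Quinox)Cl2 (5 mol %; Quinox = 2-(4,5-dihydrooxazol-2-yl)quinoline), AgSbF6 (12 mol %), aq t-BuOOH, CH2Cl2, rt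
Reagents that add atoms: tert-butyl hydroperoxide, CC(C)(C)OO
Why: Catalyst-controlled Tsuji–Wacker oxidation: peroxypalladation of the monosubstituted alkene gives the methyl ketone with Markovnikov selectivity, while the trisubstituted alkene does not react.

Step 6
Reactants: 9 (3R)-3,7-dimethyl-3-[(2R)-oxetan-2-yl]oct-6-en-2-one
Product: 10 (4R)-4,8-dimethyl-4-[(2R)-oxetan-2-yl]non-7-en-3-one
Conditions: LDA, THF, −78 °C; MeI, −78 to −20 °C
Reagents that add atoms: iodomethane, CI
Why: Kinetic enolate alkylation: the ketone can enolise only toward its methyl group because the other α-carbon is quaternary, and methylation there gives the ethyl ketone.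

Step 7
Reactants: 10 (4R)-4,8-dimethyl-4-[(2R)-oxetan-2-yl]non-7-en-3-one
Product: 11 (4R)-6-[(2R)-3,3-dimethyloxiran-2-yl]-4-methyl-4-[(2R)-oxetan-2-yl]hexan-3-one
Conditions: D-fructose-derived Shi ketone (30 mol %), Oxone, K2CO3, Bu4NHSO4, MeCN/dimethoxymethane, aq Na2B4O7 buffer, 0 °C
Reagents that add atoms: Oxone (potassium peroxymonosulfate, KHSO5), [K+].[O-]S(=O)(=O)OO
Why: Shi asymmetric epoxidation: the chiral dioxirane reacts only with the electron-rich trisubstituted alkene, its spiro transition state sets the (2R)-epoxide under reagent control, and the alkene is thereby removed before the carbenoid step.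

Step 8
Reactants: 11 (4R)-6-[(2R)-3,3-dimethyloxiran-2-yl]-4-methyl-4-[(2R)-oxetan-2-yl]hexan-3-one
Product: 13 (4R)-2-diazo-6-[(2R)-3,3-dimethyloxiran-2-yl]-4-methyl-4-[(2R)-oxetan-2-yl]hexan-3-one, via trifluoroacetyl diketone 12 (not isolated)
Conditions: LiHMDS, THF, −78 °C; CF3CO2CH2CF3; then MsN3, Et3N, H2O, MeCN, rt
Reagents that add atoms: methanesulfonyl azide, CS(=O)(=O)N=[N+]=[N-]
Why: Detrifluoroacetylative diazo transfer (a Regitz-type deacylative diazo transfer): the kinetic enolate, which can form only on the ethyl side, is trifluoroacetylated and the activated 1,3-dicarbonyl compound then takes up the diazo group from MsN3 with loss of the trifluoroacetyl group.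

Step 9
Reactants: 13 (4R)-2-diazo-6-[(2R)-3,3-dimethyloxiran-2-yl]-4-methyl-4-[(2R)-oxetan-2-yl]hexan-3-one
Product: 15 (1S,3R,4R)-3-{2-[(2R)-3,3-dimethyloxiran-2-yl]ethyl}-1,3-dimethyl-7-oxabicyclo[2.2.1]heptan-2-one, via bicyclic oxonium ylide 14 (not isolated)
Conditions: Cu(hfacac)2 (5 mol %), CH2Cl2, reflux, slow addition of 13
Reagents that add atoms: none
Why: Cu(hfacac)2 converts the diazo ketone into an electrophilic copper carbenoid at C1, the lone pair of the oxetane oxygen O7 captures it to give the bicyclic oxonium ylide 14, and a [1,2]-Stevens shift (homolysis of the exocyclic O7–C6 bond and recombination of the radical pair at C1) moves C6 from oxygen to carbon. The closest known reactions are the copper- and rhodium-mediated ring expansion of oxetanes to oxolanes by diazo compounds and the [1,2]-shift of bicyclic oxonium ylides from ether-tethered diazo ketones, which gives oxygen-bridged cycloalkanones. The oxolan-3-one ring O7–C4–C3–C2–C1 closes by attack of O7 on the carbenoid carbon (five-membered, exo to the carbon–copper double bond), and the C1–C6 bond made in the shift closes the six-membered carbocycle while the oxetane O7–C4–C5–C6 becomes the oxolane O7–C1–C6–C5–C4. The new quaternary stereocentre C1 is controlled by C4: O7 stays bonded to C4 throughout, so the one-atom bridge can span C1 and C4 on one face only and C1 should form in a single configuration, with C3 and C4 untouched. The step needs ylide formation to outrun 1,2-hydride migration and C–H insertion, which the five-membered closure onto the exposed, Lewis-basic oxetane oxygen and the electrophilic copper catalyst should secure, and it needs C6 to migrate instead of the ring-fusion carbon C4, which follows from the better overlap of the exocyclic O7–C6 bond with the ylide carbon and from the avoidance of a cyclobutanone. Cyclopropanation cannot compete because the alkene is already masked as the epoxide, and release of oxetane strain drives the shift of the unactivated primary carbon.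

Step 10
Reactants: 15 (1S,3R,4R)-3-{2-[(2R)-3,3-dimethyloxiran-2-yl]ethyl}-1,3-dimethyl-7-oxabicyclo[2.2.1]heptan-2-one
Product: 16 (1S,3R,4R)-3-[(3S)-3-bromo-4-hydroxy-4-methylpentyl]-1,3-dimethyl-7-oxabicyclo[2.2.1]heptan-2-one
Conditions: Li2NiBr4, THF, 0 °C to rt; pH 7 buffer
Reagents that add atoms: dilithium tetrabromonickelate (Li2NiBr4), [Li+].[Li+].[Ni+2].[Br-].[Br-].[Br-].[Br-]
Why: Nucleophilic epoxide opening: Li2NiBr4 delivers soft bromide by SN2 attack at the less hindered secondary carbon, so inversion there sets the (3S)-bromide and leaves a tertiary alcohol.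

Step 11
Reactants: 16 (1S,3R,4R)-3-[(3S)-3-bromo-4-hydroxy-4-methylpentyl]-1,3-dimethyl-7-oxabicyclo[2.2.1]heptan-2-one
Product: 17 (1S,3R,4R)-3-[(3S)-3-bromo-4-chloro-4-methylpentyl]-1,3-dimethyl-7-oxabicyclo[2.2.1]heptan-2-one
Conditions: SOCl2, pyridine, CH2Cl2, −20 to 0 °C
Reagents that add atoms: thionyl chloride, ClS(Cl)=O
Why: Deoxychlorination with neighbouring-group participation: the chlorosulfite ionises with help from bromine to a bromonium ion that chloride opens at the tertiary carbon, so the C–Br stereocentre is retained and the tertiary chloride is formed.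

Step 12
Reactants: 17 (1S,3R,4R)-3-[(3S)-3-bromo-4-chloro-4-methylpentyl]-1,3-dimethyl-7-oxabicyclo[2.2.1]heptan-2-one
Product: 18 (1S,3S,4R)-3-[(3S)-3-bromo-4-chloro-4-methylpentyl]-1,3-dimethyl-2-methylidene-7-oxabicyclo[2.2.1]heptane
Conditions: Cp2TiMe2, toluene, 75 °C, dark
Reagents that add atoms: dimethyltitanocene (Cp2TiMe2), [CH3-].[CH3-].[Ti+4].c1cc[cH-]c1.c1cc[cH-]c1
Why: Petasis methylenation: the titanocene methylidene formed on heating adds to the non-enolisable, hindered ketone by [2+2] cycloaddition and cycloreversion under non-basic conditions that the alkyl halides tolerate.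

Step 13
Reactants: 18 (1S,3S,4R)-3-[(3S)-3-bromo-4-chloro-4-methylpentyl]-1,3-dimethyl-2-methylidene-7-oxabicyclo[2.2.1]heptane
Product: 19 2-{[(1S,2S,3S,4R)-3-[(3S)-3-bromo-4-chloro-4-methylpentyl]-1,3-dimethyl-7-oxabicyclo[2.2.1]heptan-2-yl]methyl}-4,4,5,5-tetramethyl-1,3,2-dioxaborolane
Conditions: HBpin, RhCl(PPh3)3 (2 mol %), THF, rt
Reagents that add atoms: pinacolborane, [H]B1OC(C)(C)C(C)(C)O1
Why: Rhodium-catalysed anti-Markovnikov hydroboration: boron goes to the terminal carbon and hydrogen is delivered syn to C2 from the less hindered exo face (the side of the oxygen bridge, away from the endo methyl at C3 and the C5–C6 bridge), which sets C2 with its new side chain endo.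

Step 14
Reactants: 19 2-{[(1S,2S,3S,4R)-3-[(3S)-3-bromo-4-chloro-4-methylpentyl]-1,3-dimethyl-7-oxabicyclo[2.2.1]heptan-2-yl]methyl}-4,4,5,5-tetramethyl-1,3,2-dioxaborolane
Product: 21 2-{2-[(1S,2S,3S,4R)-3-[(3S)-3-bromo-4-chloro-4-methylpentyl]-1,3-dimethyl-7-oxabicyclo[2.2.1]heptan-2-yl]ethyl}-4,4,5,5-tetramethyl-1,3,2-dioxaborolane, via chloromethyl boronate complex 20 (not isolated)
Conditions: ICH2Cl, n-BuLi, THF, −78 °C to rt
Reagents that add atoms: chloroiodomethane, ClCI
Why: Matteson homologation: chloromethyllithium adds to boron and 1,2-migration of the primary alkyl group with loss of chloride inserts one methylene group.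

Step 15
Reactants: 22 (R)-but-3-en-2-ol
Product: 23 (2R)-but-3-en-2-yl N,N-diisopropylcarbamate
Conditions: NaH, THF, 0 °C; i-Pr2NCOCl, reflux
Reagents that add atoms: N,N-diisopropylcarbamoyl chloride, CC(C)N(C(C)C)C(Cl)=O
Why: O-Acylation of the sodium alkoxide by the carbamoyl chloride gives the carbamate without touching the stereocentre.

Step 16
Reactants: 21 2-{2-[(1S,2S,3S,4R)-3-[(3S)-3-bromo-4-chloro-4-methylpentyl]-1,3-dimethyl-7-oxabicyclo[2.2.1]heptan-2-yl]ethyl}-4,4,5,5-tetramethyl-1,3,2-dioxaborolane, 23 (2R)-but-3-en-2-yl N,N-diisopropylcarbamate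
Product: 27 (3S)-5-[(1S,2S,3S,4R)-3-[(3S)-3-bromo-4-chloro-4-methylpentyl]-1,3-dimethyl-7-oxabicyclo[2.2.1]heptan-2-yl]-3-methylpent-1-en-3-ol, via lithiated carbamate 24 (not isolated), via boronate complex 25 (not isolated), via tertiary allylic boronic ester 26 (not isolated)
Conditions: s-BuLi, TMEDA, Et2O, −78 °C (23 to 24); add 21, −78 °C to rt; then NaBO3·4H2O, THF/H2O, rt
Reagents that add atoms: sodium perborate (NaBO3·4H2O), [Na+].[Na+].O[B-]1(O)OO[B-](O)(O)OO1
Why: Lithiation–borylation followed by oxidation: deprotonation of the allylic carbamate with retention, borylation with retention, 1,2-metallate rearrangement with inversion and C–B oxidation with retention should carry the configuration of (R)-but-3-en-2-ol into the (3S)-tertiary allylic alcohol.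

Compound list

1 | geranyl acetate, (2E)-3,7-dimethylocta-2,6-dien-1-yl acetate | CC(C)=CCC/C(C)=C/COC(C)=O | starting material
2 | 2-[(2E)-3,7-dimethylocta-2,6-dien-1-yl]-4,4,5,5-tetramethyl-1,3,2-dioxaborolane | CC(C)=CCC/C(C)=C/CB1OC(C)(C)C(C)(C)O1 | intermediate
3 | 3-[(tert-butyldimethylsilyl)oxy]propanal | O=CCCO[Si](C)(C)C(C)(C)C | starting material
4 | 2-{[(3R,4S)-1-[(tert-butyldimethylsilyl)oxy]-4-ethenyl-4,8-dimethylnon-7-en-3-yl]oxy}-4,4,5,5-tetramethyl-1,3,2-dioxaborolane | C=C[C@](C)(CCC=C(C)C)[C@@H](CCO[Si](C)(C)C(C)(C)C)OB1OC(C)(C)C(C)(C)O1 | intermediate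
5 | (3R,4S)-1-[(tert-butyldimethylsilyl)oxy]-4-ethenyl-4,8-dimethylnon-7-en-3-ol | C=C[C@](C)(CCC=C(C)C)[C@H](O)CCO[Si](C)(C)C(C)(C)C | intermediate
6 | (3R,4S)-4-ethenyl-4,8-dimethylnon-7-ene-1,3-diol | C=C[C@](C)(CCC=C(C)C)[C@H](O)CCO | intermediate
7 | (3R,4S)-4-ethenyl-3-hydroxy-4,8-dimethylnon-7-en-1-yl 4-methylbenzenesulfonate | C=C[C@](C)(CCC=C(C)C)[C@H](O)CCOS(=O)(=O)c1ccc(C)cc1 | intermediate
8 | (2R)-2-[(3S)-3,7-dimethylocta-1,6-dien-3-yl]oxetane | C=C[C@](C)(CCC=C(C)C)[C@H]1CCO1 | intermediate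
9 | (3R)-3,7-dimethyl-3-[(2R)-oxetan-2-yl]oct-6-en-2-one | CC(=O)[C@](C)(CCC=C(C)C)[C@H]1CCO1 | intermediate
10 | (4R)-4,8-dimethyl-4-[(2R)-oxetan-2-yl]non-7-en-3-one | CCC(=O)[C@](C)(CCC=C(C)C)[C@H]1CCO1 | intermediate
11 | (4R)-6-[(2R)-3,3-dimethyloxiran-2-yl]-4-methyl-4-[(2R)-oxetan-2-yl]hexan-3-one | CCC(=O)[C@](C)(CC[C@H]1OC1(C)C)[C@H]2CCO2 | intermediate
12 | (5R)-7-[(2R)-3,3-dimethyloxiran-2-yl]-1,1,1-trifluoro-3,5-dimethyl-5-[(2R)-oxetan-2-yl]heptane-2,4-dione (C3 epimers) | CC(C(=O)C(F)(F)F)C(=O)[C@](C)(CC[C@H]1OC1(C)C)[C@H]2CCO2 | intermediate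
13 | (4R)-2-diazo-6-[(2R)-3,3-dimethyloxiran-2-yl]-4-methyl-4-[(2R)-oxetan-2-yl]hexan-3-one | CC(=[N+]=[N-])C(=O)[C@](C)(CC[C@H]1OC1(C)C)[C@H]2CCO2 | intermediate
14 | (4R,5R)-4-{2-[(2R)-3,3-dimethyloxiran-2-yl]ethyl}-2,4-dimethyl-3-oxo-1-oxoniabicyclo[3.2.0]heptan-2-ide (oxonium ylide) | C[C-]1C(=O)[C@](C)(CC[C@H]2OC2(C)C)[C@H]3CC[O+]13 | intermediate
15 | (1S,3R,4R)-3-{2-[(2R)-3,3-dimethyloxiran-2-yl]ethyl}-1,3-dimethyl-7-oxabicyclo[2.2.1]heptan-2-one | O=C1[C@](C)(CC[C@H]2OC2(C)C)[C@H]3CC[C@]1(C)O3 | intermediate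
16 | (1S,3R,4R)-3-[(3S)-3-bromo-4-hydroxy-4-methylpentyl]-1,3-dimethyl-7-oxabicyclo[2.2.1]heptan-2-one | O=C1[C@](C)(CC[C@H](Br)C(C)(C)O)[C@H]2CC[C@]1(C)O2 | intermediate
17 | (1S,3R,4R)-3-[(3S)-3-bromo-4-chloro-4-methylpentyl]-1,3-dimethyl-7-oxabicyclo[2.2.1]heptan-2-one | O=C1[C@](C)(CC[C@H](Br)C(C)(C)Cl)[C@H]2CC[C@]1(C)O2 | intermediate
18 | (1S,3S,4R)-3-[(3S)-3-bromo-4-chloro-4-methylpentyl]-1,3-dimethyl-2-methylidene-7-oxabicyclo[2.2.1]heptane | C=C1[C@](C)(CC[C@H](Br)C(C)(C)Cl)[C@H]2CC[C@]1(C)O2 | intermediate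
19 | 2-{[(1S,2S,3S,4R)-3-[(3S)-3-bromo-4-chloro-4-methylpentyl]-1,3-dimethyl-7-oxabicyclo[2.2.1]heptan-2-yl]methyl}-4,4,5,5-tetramethyl-1,3,2-dioxaborolane | CC1(C)OB(C[C@H]2[C@](C)(CC[C@H](Br)C(C)(C)Cl)[C@H]3CC[C@]2(C)O3)OC1(C)C | intermediate
20 | lithium (chloromethyl)boronate complex of 19 | [Li+].ClC[B-]1(C[C@H]2[C@](C)(CC[C@H](Br)C(C)(C)Cl)[C@H]3CC[C@]2(C)O3)OC(C)(C)C(C)(C)O1 | intermediate
21 | 2-{2-[(1S,2S,3S,4R)-3-[(3S)-3-bromo-4-chloro-4-methylpentyl]-1,3-dimethyl-7-oxabicyclo[2.2.1]heptan-2-yl]ethyl}-4,4,5,5-tetramethyl-1,3,2-dioxaborolane | CC1(C)OB(CC[C@H]2[C@](C)(CC[C@H](Br)C(C)(C)Cl)[C@H]3CC[C@]2(C)O3)OC1(C)C | intermediate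
22 | (R)-but-3-en-2-ol | C=C[C@@H](C)O | starting material
23 | (2R)-but-3-en-2-yl N,N-diisopropylcarbamate | C=C[C@@H](C)OC(=O)N(C(C)C)C(C)C | intermediate
24 | [(2R)-2-(N,N-diisopropylcarbamoyloxy)but-3-en-2-yl]lithium | C=C[C@@]([Li])(C)OC(=O)N(C(C)C)C(C)C | intermediate
25 | lithium boronate complex from 24 and 21 | [Li+].C=C[C@@]([B-]1(CC[C@H]2[C@](C)(CC[C@H](Br)C(C)(C)Cl)[C@H]3CC[C@]2(C)O3)OC(C)(C)C(C)(C)O1)(C)OC(=O)N(C(C)C)C(C)C | intermediate
26 | 2-[(3R)-5-[(1S,2S,3S,4R)-3-[(3S)-3-bromo-4-chloro-4-methylpentyl]-1,3-dimethyl-7-oxabicyclo[2.2.1]heptan-2-yl]-3-methylpent-1-en-3-yl]-4,4,5,5-tetramethyl-1,3,2-dioxaborolane | C=C[C@](C)(CC[C@H]1[C@](C)(CC[C@H](Br)C(C)(C)Cl)[C@H]2CC[C@]1(C)O2)B3OC(C)(C)C(C)(C)O3 | intermediate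
27 | (3S)-5-[(1S,2S,3S,4R)-3-[(3S)-3-bromo-4-chloro-4-methylpentyl]-1,3-dimethyl-7-oxabicyclo[2.2.1]heptan-2-yl]-3-methylpent-1-en-3-ol | C=C[C@@](C)(O)CC[C@H]1[C@](C)(CC[C@H](Br)C(C)(C)Cl)[C@H]2CC[C@]1(C)O2 | target

Total step count: 16. Longest linear sequence: 15 steps (steps 1 to 14 and step 16; step 15 is a one-step side branch).

Steps most likely to fail

Step 9. The copper carbenoid may be lost by 1,2-hydride migration from its methyl group to give a vinyl ketone. After ylide formation, β-elimination or migration of the ring-fusion carbon C4 may also win, because the shift of the unactivated primary carbon C6 is slow. The fallback sets out from 11 and comes back at 15; it carries out the same ring enlargement stepwise and without a carbenoid. The silyl enol ether of 11 (LiHMDS, TMSCl, THF, −78 °C) is brominated with NBS to (4R)-2-bromo-6-[(2R)-3,3-dimethyloxiran-2-yl]-4-methyl-4-[(2R)-oxetan-2-yl]hexan-3-one F1. On warming in MeCN with catalytic Bu4NBr, the oxetane oxygen should displace the activated α-bromide (5-exo-tet), and bromide should reopen the strained oxetanium ion at its primary carbon C6. This should give (4R,5R)-5-(2-bromoethyl)-4-{2-[(2R)-3,3-dimethyloxiran-2-yl]ethyl}-2,4-dimethyloxolan-3-one F2. KHMDS (THF, −78 to 0 °C) then forms the enolate at C1, and intramolecular alkylation by the bromoethyl arm closes the C1–C6 bond to 15; the bridge again fixes the configuration at C1.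

Step 10. Lewis-acid-assisted ionisation of the epoxide at its tertiary carbon may give the regioisomeric tertiary bromide or a Meinwald-type rearrangement in place of SN2 attack at the secondary carbon. The fallback sets out from 15 and comes back at 16; it uses a cyclic sulfate, which reacts with bromide without a Lewis acid.
- Acid-catalysed hydrolysis (HClO4 cat., THF/H2O; water enters at the tertiary carbon, the secondary C–O bond is kept) gives (1S,3R,4R)-3-[(3R)-3,4-dihydroxy-4-methylpentyl]-1,3-dimethyl-7-oxabicyclo[2.2.1]heptan-2-one F3.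
- SOCl2 and Et3N (CH2Cl2, 0 °C) give the cyclic sulfite (1S,3R,4R)-3-{2-[(4R)-5,5-dimethyl-2-oxo-1,3,2-dioxathiolan-4-yl]ethyl}-1,3-dimethyl-7-oxabicyclo[2.2.1]heptan-2-one F4, which is not isolated.
- RuCl3 (cat.) and NaIO4 (MeCN/H2O) oxidise it to the cyclic sulfate (1S,3R,4R)-3-{2-[(4R)-5,5-dimethyl-2,2-dioxo-1,3,2-dioxathiolan-4-yl]ethyl}-1,3-dimethyl-7-oxabicyclo[2.2.1]heptan-2-one F5.
- LiBr in THF should open it by SN2 at the secondary carbon with inversion to the lithium salt of (1S,3R,4R)-3-[(3S)-3-bromo-4-methyl-4-(sulfonatooxy)pentyl]-1,3-dimethyl-7-oxabicyclo[2.2.1]heptan-2-one F6.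
- Hydrolysis of the sulfate ester (H2SO4 cat., H2O, THF) gives 16.

Step 12. The two quaternary carbons beside the carbonyl group may block the [2+2] addition of the titanocene methylidene, and long heating may cause loss of HCl from the tertiary chloride. The fallback sets out from 17 and comes back at 21, so that 18, 19 and 20 are bypassed.
- The small nucleophile CH2=CHMgBr with CeCl3 (THF, −78 °C) should add from the exo face, and the alkoxide is trapped with ClCO2Me as methyl (1S,2S,3R,4R)-3-[(3S)-3-bromo-4-chloro-4-methylpentyl]-2-ethenyl-1,3-dimethyl-7-oxabicyclo[2.2.1]heptan-2-yl carbonate F7.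
- Tsuji reduction (Pd(OAc)2, PBu3, HCO2NH4, THF, 40 °C) ionises the endo carbonate with inversion, so zerovalent palladium ends on the exo face and delivers hydride to the more substituted allyl terminus C2 from that face. This should give (1S,2S,3S,4R)-3-[(3S)-3-bromo-4-chloro-4-methylpentyl]-2-ethenyl-1,3-dimethyl-7-oxabicyclo[2.2.1]heptane F8, with C2 set by stereospecific delivery and not by steric bias alone.
- Anti-Markovnikov hydroboration of the vinyl group (HBpin, RhCl(PPh3)3, THF, rt) gives 21.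

Further compounds

F1 | step 9 | (4R)-2-bromo-6-[(2R)-3,3-dimethyloxiran-2-yl]-4-methyl-4-[(2R)-oxetan-2-yl]hexan-3-one (C2 epimers) | CC(Br)C(=O)[C@](C)(CC[C@H]1OC1(C)C)[C@H]2CCO2
F2 | step 9 | (4R,5R)-5-(2-bromoethyl)-4-{2-[(2R)-3,3-dimethyloxiran-2-yl]ethyl}-2,4-dimethyloxolan-3-one (C2 epimers) | CC1C(=O)[C@](C)(CC[C@H]2OC2(C)C)[C@@H](CCBr)O1
F3 | step 10 | (1S,3R,4R)-3-[(3R)-3,4-dihydroxy-4-methylpentyl]-1,3-dimethyl-7-oxabicyclo[2.2.1]heptan-2-one | O=C1[C@](C)(CC[C@@H](O)C(C)(C)O)[C@H]2CC[C@]1(C)O2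
F4 | step 10 | (1S,3R,4R)-3-{2-[(4R)-5,5-dimethyl-2-oxo-1,3,2-dioxathiolan-4-yl]ethyl}-1,3-dimethyl-7-oxabicyclo[2.2.1]heptan-2-one | O=C1[C@](C)(CC[C@H]3OS(=O)OC3(C)C)[C@H]2CC[C@]1(C)O2
F5 | step 10 | (1S,3R,4R)-3-{2-[(4R)-5,5-dimethyl-2,2-dioxo-1,3,2-dioxathiolan-4-yl]ethyl}-1,3-dimethyl-7-oxabicyclo[2.2.1]heptan-2-one | O=C1[C@](C)(CC[C@H]3OS(=O)(=O)OC3(C)C)[C@H]2CC[C@]1(C)O2
F6 | step 10 | lithium salt of (1S,3R,4R)-3-[(3S)-3-bromo-4-methyl-4-(sulfonatooxy)pentyl]-1,3-dimethyl-7-oxabicyclo[2.2.1]heptan-2-one | [Li+].O=C1[C@](C)(CC[C@H](Br)C(C)(C)OS(=O)(=O)[O-])[C@H]2CC[C@]1(C)O2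
F7 | step 12 | methyl (1S,2S,3R,4R)-3-[(3S)-3-bromo-4-chloro-4-methylpentyl]-2-ethenyl-1,3-dimethyl-7-oxabicyclo[2.2.1]heptan-2-yl carbonate | C=C[C@]1(OC(=O)OC)[C@](C)(CC[C@H](Br)C(C)(C)Cl)[C@H]2CC[C@]1(C)O2
F8 | step 12 | (1S,2S,3S,4R)-3-[(3S)-3-bromo-4-chloro-4-methylpentyl]-2-ethenyl-1,3-dimethyl-7-oxabicyclo[2.2.1]heptane | C=C[C@H]1[C@](C)(CC[C@H](Br)C(C)(C)Cl)[C@H]2CC[C@]1(C)O2
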